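**Retrosynthetic overview**

- The 30-membered ring is opened at its two ester C–O bonds: a Yamaguchi esterification (C1 acid of the methoxy half with C14′–OH of the epoxide half) and, as the last ring-forming step, a Yamaguchi macrolactonisation (C1′ acid with C14–OH).
- Both halves come from one aldehyde, (S)-OHC–CMe2–CH(OTES)–CH=CH–Me. Its C15–C16 bond is made by a Kiyooka–Mukaiyama aldol of crotonaldehyde, and the C13–C14 bond by a catalyst-controlled allenylboration (the propargyl form of carbonyl allylation), which gives the 14R or the 14′S homopropargylic alcohol depending on the catalyst antipode.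
- Methoxy half: C6 comes from a crossed Claisen condensation followed by Noyori transfer hydrogenation; the oxazole from serine (oxazoline first, then oxidation); the all-Z triene from two Sonogashira couplings onto (Z)-1,2-dichloroethene and a Zn(Cu/Ag) reduction.
- Epoxide half: Sonogashira coupling with (Z)-3-iodoallyl alcohol, Sharpless epoxidation (cis-epoxide), semihydrogenation, then Wittig and Horner–Wadsworth–Emmons olefinations that bring in the second oxazole preformed.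
- Order of ring formation: oxazoline then oxazole of the methoxy half, epoxide, macrocycle.

Assumption: the SMILES is taken literally (methoxy half 6R,7Z,9Z,11Z,14R,16S,17E; epoxide half 5′E,7′E,9′S,10′R,11′Z,14′S,16′S,17′E; disorazole numbering, primes for the epoxide half). The reagent antipodes in steps 1, 5, 6 and 8 were assigned from literature precedent and stereochemical models; the product configurations are to be confirmed by Mosher analysis.

**Route**

Step 1
Reactants: 1 (E)-but-2-enal; 2 1-methoxy-2-methyl-1-(trimethylsilyloxy)prop-1-ene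
Product: 3 methyl (3S,4E)-3-hydroxy-2,2-dimethylhex-4-enoate
Conditions: N-Ts-D-valine (1.0 equiv), BH3·THF (1.0 equiv), CH2Cl2, 0 °C→rt; then 1, 2, −78 °C; pH 7 buffer
Reagents that add atoms: none
Why: Kiyooka–Mukaiyama aldol in which the D-valine-derived oxazaborolidinone activates the enal for 1,2-attack of the ketene silyl acetal on its Re face, setting C16 as S (about 90% ee, upgraded later because every downstream intermediate is a separable diastereomer).

Step 2
Reactants: 3 methyl (3S,4E)-3-hydroxy-2,2-dimethylhex-4-enoate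
Product: 4 methyl (3S,4E)-2,2-dimethyl-3-(triethylsilyloxy)hex-4-enoate
Conditions: TESOTf, 2,6-lutidine, CH2Cl2, −78→0 °C
Reagents that add atoms: triethylsilyl trifluoromethanesulfonate, CC[Si](CC)(CC)OS(=O)(=O)C(F)(F)F
Why: Silyl ether formation with the triflate, which overcomes the neopentyl hindrance and blocks retro-aldol cleavage in the following steps.

Step 3
Reactants: 4 methyl (3S,4E)-2,2-dimethyl-3-(triethylsilyloxy)hex-4-enoate
Product: 5 (3S,4E)-2,2-dimethyl-3-(triethylsilyloxy)hex-4-en-1-ol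
Conditions: iBu2AlH (2.5 equiv), CH2Cl2, −78→0 °C; aqueous potassium sodium tartrate
Reagents that add atoms: none
Why: Hydride reduction of the hindered ester to the primary alcohol, leaving the silyl ether and the alkene untouched.

Step 4
Reactants: 5 (3S,4E)-2,2-dimethyl-3-(triethylsilyloxy)hex-4-en-1-ol
Product: 6 (3S,4E)-2,2-dimethyl-3-(triethylsilyloxy)hex-4-enal
Conditions: Dess–Martin periodinane, CH2Cl2, 0 °C→rt
Reagents that add atoms: none
Why: Dess–Martin oxidation of a neopentyl alcohol gives the aldehyde, which has no α-hydrogen and so cannot epimerise or enolise.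

Step 5
Reactants: 6 (3S,4E)-2,2-dimethyl-3-(triethylsilyloxy)hex-4-enal; 7 4,4,5,5-tetramethyl-2-(propa-1,2-dien-1-yl)-1,3,2-dioxaborolane
Product: 9 (4R,6S,7E)-5,5-dimethyl-6-(triethylsilyloxy)non-7-en-1-yn-4-ol, via its O-pinacolboryl ether 8 (not isolated)
Conditions: (R)-3,3′-bis(2,4,6-triisopropylphenyl)-1,1′-binaphthyl-2,2′-diyl hydrogen phosphate (10 mol %), 4 Å MS, toluene, −20→0 °C; then H2O
Reagents that add atoms: none
Why: Chiral-phosphoric-acid-catalysed allenylboration (carbonyl propargylation through a closed six-membered SE2′ transition state) in which the (R)-catalyst directs the propargyl unit to the Re face of the aldehyde, setting C14 as R (1,3-syn) under catalyst control.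

Step 6
Reactants: 6 (3S,4E)-2,2-dimethyl-3-(triethylsilyloxy)hex-4-enal; 7 4,4,5,5-tetramethyl-2-(propa-1,2-dien-1-yl)-1,3,2-dioxaborolane
Product: 11 (4S,6S,7E)-5,5-dimethyl-6-(triethylsilyloxy)non-7-en-1-yn-4-ol, via its O-pinacolboryl ether 10 (not isolated)
Conditions: (S)-3,3′-bis(2,4,6-triisopropylphenyl)-1,1′-binaphthyl-2,2′-diyl hydrogen phosphate (10 mol %), 4 Å MS, toluene, −20→0 °C; then H2O
Reagents that add atoms: none
Why: The same allenylboration with the enantiomeric catalyst attacks the Si face and sets C14′ as S (1,3-anti), so both epimers needed come from one aldehyde.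

Step 7
Reactants: 12 ethyl 3-(trimethylsilyl)prop-2-ynoate; 13 tert-butyl acetate
Product: 15 tert-butyl 3-oxo-5-(trimethylsilyl)pent-4-ynoate, via lithium enolate of tert-butyl acetate 14 (not isolated)
Conditions: LiN(iPr)2 (2.1 equiv), 13, THF, −78 °C; then 12, −78 °C; AcOH
Reagents that add atoms: none
Why: Crossed Claisen condensation in which the silyl group shields the β-carbon so the enolate adds 1,2, and deprotonation of the β-keto ester by the second equivalent of enolate drives it to completion.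

Step 8
Reactants: 15 tert-butyl 3-oxo-5-(trimethylsilyl)pent-4-ynoate
Product: 16 tert-butyl (3R)-3-hydroxy-5-(trimethylsilyl)pent-4-ynoate
Conditions: RuCl(p-cymene)[(R,R)-TsNCHPhCHPhNH2] (1 mol %), HCO2H/Et3N (5:2), CH2Cl2, rt
Reagents that add atoms: none
Why: Noyori asymmetric transfer hydrogenation of an alkynyl ketone, where the alkyne takes the place of the aryl group in the transition state so the (R,R)-catalyst gives the (R)-propargylic alcohol that becomes C6.

Step 9
Reactants: 16 tert-butyl (3R)-3-hydroxy-5-(trimethylsilyl)pent-4-ynoate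
Product: 17 tert-butyl (3R)-3-methoxy-5-(trimethylsilyl)pent-4-ynoate
Conditions: Me3OBF4, 1,8-bis(dimethylamino)naphthalene, 4 Å MS, CH2Cl2, 0 °C→rt
Reagents that add atoms: trimethyloxonium tetrafluoroborate, C[O+](C)C.F[B-](F)(F)F
Why: O-Methylation with Meerwein salt and a non-nucleophilic base avoids the retro-aldol and β-elimination that alkoxide conditions would cause in a β-hydroxy ester.

Step 10
Reactants: 17 tert-butyl (3R)-3-methoxy-5-(trimethylsilyl)pent-4-ynoate
Product: 18 (3R)-3-methoxy-5-(trimethylsilyl)pent-4-ynoic acid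
Conditions: CF3CO2H/CH2Cl2 (1:4), 0 °C→rt
Reagents that add atoms: none
Why: Acidolysis of the tert-butyl ester (loss of isobutene) frees the acid without base, so the β-methoxy group is not eliminated and the alkynylsilane stays on.

Step 11
Reactants: 18 (3R)-3-methoxy-5-(trimethylsilyl)pent-4-ynoic acid; 19 methyl L-serinate hydrochloride
Product: 20 methyl N-[(3R)-3-methoxy-5-(trimethylsilyl)pent-4-ynoyl]-L-serinate
Conditions: EDC·HCl, HOBt, iPr2NEt, CH2Cl2, 0 °C→rt
Reagents that add atoms: none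
Why: Carbodiimide amide coupling through the HOBt active ester, which acylates the amine selectively over the serine hydroxyl.

Step 12
Reactants: 20 methyl N-[(3R)-3-methoxy-5-(trimethylsilyl)pent-4-ynoyl]-L-serinate
Product: 21 methyl (4S)-2-[(2R)-2-methoxy-4-(trimethylsilyl)but-3-yn-1-yl]-4,5-dihydro-1,3-oxazole-4-carboxylate
Conditions: Et2NSF3, CH2Cl2, −78 °C; then K2CO3, −78 °C→rt
Reagents that add atoms: none
Why: Wipf–Williams cyclodehydration, in which the activated serine hydroxyl is displaced by the amide oxygen to close the oxazoline under mild conditions.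

Step 13
Reactants: 21 methyl (4S)-2-[(2R)-2-methoxy-4-(trimethylsilyl)but-3-yn-1-yl]-4,5-dihydro-1,3-oxazole-4-carboxylate
Product: 22 methyl 2-[(2R)-2-methoxy-4-(trimethylsilyl)but-3-yn-1-yl]-1,3-oxazole-4-carboxylate
Conditions: BrCCl3, DBU, CH2Cl2, 0 °C→rt
Reagents that add atoms: none
Why: Oxazoline-to-oxazole oxidation by C4 bromination and elimination of HBr, with the alkyne kept silylated so it cannot be brominated.

Step 14
Reactants: 22 methyl 2-[(2R)-2-methoxy-4-(trimethylsilyl)but-3-yn-1-yl]-1,3-oxazole-4-carboxylate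
Product: 23 methyl 2-[(2R)-2-methoxybut-3-yn-1-yl]-1,3-oxazole-4-carboxylate
Conditions: K2CO3 (0.2 equiv), MeOH, 0 °C
Reagents that add atoms: none
Why: Methanolysis of the alkynylsilane gives the terminal alkyne, and methanol as solvent leaves the methyl ester unchanged.

Step 15
Reactants: 9 (4R,6S,7E)-5,5-dimethyl-6-(triethylsilyloxy)non-7-en-1-yn-4-ol; 24 (Z)-1,2-dichloroethene
Product: 25 (1Z,6R,8S,9E)-1-chloro-7,7-dimethyl-8-(triethylsilyloxy)undeca-1,9-dien-3-yn-6-ol
Conditions: 24 (5 equiv), Pd(PPh3)4 (5 mol %), CuI (10 mol %), n-BuNH2, benzene, rt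
Reagents that add atoms: none
Why: Sonogashira coupling that stops at mono-substitution because the dichloroethene is in excess, with retention of the Z geometry that becomes C9=C10.

Step 16
Reactants: 25 (1Z,6R,8S,9E)-1-chloro-7,7-dimethyl-8-(triethylsilyloxy)undeca-1,9-dien-3-yn-6-ol; 23 methyl 2-[(2R)-2-methoxybut-3-yn-1-yl]-1,3-oxazole-4-carboxylate
Product: 26 methyl 2-[(2R,5Z,10R,12S,13E)-10-hydroxy-2-methoxy-11,11-dimethyl-12-(triethylsilyloxy)pentadeca-5,13-diene-3,7-diyn-1-yl]-1,3-oxazole-4-carboxylate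
Conditions: Pd(PPh3)4 (5 mol %), CuI (15 mol %), n-BuNH2 (2 equiv), benzene, rt
Reagents that add atoms: none
Why: Second Sonogashira coupling, in which the alkyne-activated (Z)-vinyl chloride adds oxidatively to zerovalent palladium and couples with retention to give the (Z)-enediyne.

Step 17
Reactants: 26 methyl 2-[(2R,5Z,10R,12S,13E)-10-hydroxy-2-methoxy-11,11-dimethyl-12-(triethylsilyloxy)pentadeca-5,13-diene-3,7-diyn-1-yl]-1,3-oxazole-4-carboxylate
Product: 27 methyl 2-[(2R,3Z,5Z,7Z,10R,12S,13E)-10-hydroxy-2-methoxy-11,11-dimethyl-12-(triethylsilyloxy)pentadeca-3,5,7,13-tetraen-1-yl]-1,3-oxazole-4-carboxylate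
Conditions: Zn dust (activated with Cu(OAc)2 then AgNO3), MeOH/H2O (1:1), rt, dark
Reagents that add atoms: none
Why: Boland reduction adds hydrogen cis to conjugated triple bonds only, giving the 7Z,9Z,11Z triene and leaving isolated alkenes alone; everything after this step is run at or below room temperature.

Step 18
Reactants: 27 methyl 2-[(2R,3Z,5Z,7Z,10R,12S,13E)-10-hydroxy-2-methoxy-11,11-dimethyl-12-(triethylsilyloxy)pentadeca-3,5,7,13-tetraen-1-yl]-1,3-oxazole-4-carboxylate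
Product: 28 2-[(2R,3Z,5Z,7Z,10R,12S,13E)-10-hydroxy-2-methoxy-11,11-dimethyl-12-(triethylsilyloxy)pentadeca-3,5,7,13-tetraen-1-yl]-1,3-oxazole-4-carboxylic acid
Conditions: LiOH·H2O, THF/H2O (3:1), 0 °C→rt; cold dilute HCl to pH 4
Reagents that add atoms: lithium hydroxide, [Li+].[OH-]
Why: Saponification of the only ester present, under conditions too weakly basic to deprotonate C5 or remove the hindered triethylsilyl ether.

Step 19
Reactants: 28 2-[(2R,3Z,5Z,7Z,10R,12S,13E)-10-hydroxy-2-methoxy-11,11-dimethyl-12-(triethylsilyloxy)pentadeca-3,5,7,13-tetraen-1-yl]-1,3-oxazole-4-carboxylic acid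
Product: 30 2-[(2R,3Z,5Z,7Z,10R,12S,13E)-2-methoxy-11,11-dimethyl-12-(triethylsilyloxy)-10-(trimethylsilyloxy)pentadeca-3,5,7,13-tetraen-1-yl]-1,3-oxazole-4-carboxylic acid, via its trimethylsilyl ester 29 (not isolated)
Conditions: Me3SiCl, imidazole, CH2Cl2, 0 °C; then pH 7 buffer/MeOH, 0 °C
Reagents that add atoms: chlorotrimethylsilane, C[Si](C)(C)Cl
Why: Transient silylation of both the C14 hydroxyl and the acid, after which the silyl ester hydrolyses at once at pH 7 while the hindered secondary silyl ether stays on, masking C14–OH for the one esterification.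

Step 20
Reactants: 31 methyl prop-2-ynoate
Product: 32 methyl (2Z)-3-iodoprop-2-enoate
Conditions: NaI, AcOH, 70 °C
Reagents that add atoms: sodium iodide, [Na+].[I-]
Why: Conjugate hydroiodination of the ynoate, which proceeds by anti addition and gives the Z-iodoacrylate.

Step 21
Reactants: 32 methyl (2Z)-3-iodoprop-2-enoate
Product: 33 (2Z)-3-iodoprop-2-en-1-ol
Conditions: iBu2AlH, CH2Cl2, −78 °C
Reagents that add atoms: none
Why: 1,2-Reduction of the ester at low temperature keeps the vinyl iodide and its Z geometry.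

Step 22
Reactants: 11 (4S,6S,7E)-5,5-dimethyl-6-(triethylsilyloxy)non-7-en-1-yn-4-ol; 33 (2Z)-3-iodoprop-2-en-1-ol
Product: 34 (2Z,7S,9S,10E)-8,8-dimethyl-9-(triethylsilyloxy)dodeca-2,10-dien-4-yne-1,7-diol
Conditions: PdCl2(PPh3)2 (3 mol %), CuI (6 mol %), Et3N, THF, rt
Reagents that add atoms: none
Why: Sonogashira coupling of a vinyl iodide goes at room temperature with retention of the Z geometry and tolerates both free hydroxyls.

Step 23
Reactants: 34 (2Z,7S,9S,10E)-8,8-dimethyl-9-(triethylsilyloxy)dodeca-2,10-dien-4-yne-1,7-diol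
Product: 35 (4S,6S,7E)-1-[(2R,3S)-3-(hydroxymethyl)oxiran-2-yl]-5,5-dimethyl-6-(triethylsilyloxy)non-7-en-1-yn-4-ol
Conditions: Ti(OiPr)4 (1.1 equiv), L-(+)-diethyl tartrate (1.3 equiv), t-BuOOH, 4 Å MS, CH2Cl2, −25 °C
Reagents that add atoms: tert-butyl hydroperoxide, CC(C)(C)OO
Why: Sharpless asymmetric epoxidation, which touches only the allylic-alcohol alkene; L-(+)-tartrate gives the (2S,3R)-type cis-epoxy alcohol from a Z-allylic alcohol, which is 9′S,10′R, and the minor diastereomer is removed by chromatography.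

Step 24
Reactants: 35 (4S,6S,7E)-1-[(2R,3S)-3-(hydroxymethyl)oxiran-2-yl]-5,5-dimethyl-6-(triethylsilyloxy)non-7-en-1-yn-4-ol
Product: 36 (1Z,4S,6S,7E)-1-[(2R,3S)-3-(hydroxymethyl)oxiran-2-yl]-5,5-dimethyl-6-(triethylsilyloxy)nona-1,7-dien-4-ol
Conditions: H2 (1 atm), Pd/CaCO3 poisoned with Pb(OAc)2, quinoline, EtOAc, rt
Reagents that add atoms: none
Why: Lindlar-type syn semihydrogenation of the only alkyne gives the 11′Z alkene, with quinoline suppressing over-reduction and epoxide hydrogenolysis.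

Step 25
Reactants: 36 (1Z,4S,6S,7E)-1-[(2R,3S)-3-(hydroxymethyl)oxiran-2-yl]-5,5-dimethyl-6-(triethylsilyloxy)nona-1,7-dien-4-ol
Product: 37 (2R,3R)-3-[(1Z,4S,6S,7E)-4-hydroxy-5,5-dimethyl-6-(triethylsilyloxy)nona-1,7-dien-1-yl]oxirane-2-carbaldehyde
Conditions: TEMPO (10 mol %), PhI(OAc)2, CH2Cl2, 0 °C→rt
Reagents that add atoms: none
Why: Oxoammonium (TEMPO) oxidation takes the primary alcohol and leaves the hindered neopentyl secondary alcohol, giving the cis-epoxy aldehyde, which is used at once.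

Step 26
Reactants: 37 (2R,3R)-3-[(1Z,4S,6S,7E)-4-hydroxy-5,5-dimethyl-6-(triethylsilyloxy)nona-1,7-dien-1-yl]oxirane-2-carbaldehyde; 38 (triphenylphosphoranylidene)acetaldehyde
Product: 39 (2E)-3-{(2S,3R)-3-[(1Z,4S,6S,7E)-4-hydroxy-5,5-dimethyl-6-(triethylsilyloxy)nona-1,7-dien-1-yl]oxiran-2-yl}prop-2-enal
Conditions: 38 (1.3 equiv), benzene, rt
Reagents that add atoms: none
Why: Wittig reaction of a stabilised ylide under neutral conditions gives the E-enal (7′E) without epimerising the epoxy aldehyde, which is more reactive than the product enal.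

Step 27
Reactants: 40 methyl 2-(chloromethyl)-1,3-oxazole-4-carboxylate
Product: 41 methyl 2-[(diethoxyphosphoryl)methyl]-1,3-oxazole-4-carboxylate
Conditions: P(OEt)3 (neat), 140 °C
Reagents that add atoms: triethyl phosphite, CCOP(OCC)OCC
Why: Michaelis–Arbuzov reaction of the activated heteroaryl-methyl chloride gives the phosphonate.

Step 28
Reactants: 39 (2E)-3-{(2S,3R)-3-[(1Z,4S,6S,7E)-4-hydroxy-5,5-dimethyl-6-(triethylsilyloxy)nona-1,7-dien-1-yl]oxiran-2-yl}prop-2-enal; 41 methyl 2-[(diethoxyphosphoryl)methyl]-1,3-oxazole-4-carboxylate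
Product: 42 methyl 2-[(1E,3E)-4-{(2S,3R)-3-[(1Z,4S,6S,7E)-4-hydroxy-5,5-dimethyl-6-(triethylsilyloxy)nona-1,7-dien-1-yl]oxiran-2-yl}buta-1,3-dien-1-yl]-1,3-oxazole-4-carboxylate
Conditions: 41 (1.5 equiv), LiN(SiMe3)2, THF, −78 °C; then 39, −78→−20 °C
Reagents that add atoms: none
Why: Horner–Wadsworth–Emmons olefination with a stabilised phosphonate anion gives the new alkene E (5′E), and the preformed anion is not basic enough to open the epoxide or disturb the free hydroxyl.

Step 29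
Reactants: 30 2-[(2R,3Z,5Z,7Z,10R,12S,13E)-2-methoxy-11,11-dimethyl-12-(triethylsilyloxy)-10-(trimethylsilyloxy)pentadeca-3,5,7,13-tetraen-1-yl]-1,3-oxazole-4-carboxylic acid; 42 methyl 2-[(1E,3E)-4-{(2S,3R)-3-[(1Z,4S,6S,7E)-4-hydroxy-5,5-dimethyl-6-(triethylsilyloxy)nona-1,7-dien-1-yl]oxiran-2-yl}buta-1,3-dien-1-yl]-1,3-oxazole-4-carboxylate
Product: 44 (1Z,4S,6S,7E)-1-{(2R,3S)-3-[(1E,3E)-4-(4-methoxycarbonyl-1,3-oxazol-2-yl)buta-1,3-dien-1-yl]oxiran-2-yl}-5,5-dimethyl-6-(triethylsilyloxy)nona-1,7-dien-4-yl 2-[(2R,3Z,5Z,7Z,10R,12S,13E)-2-methoxy-11,11-dimethyl-12-(triethylsilyloxy)-10-(trimethylsilyloxy)pentadeca-3,5,7,13-tetraen-1-yl]-1,3-oxazole-4-carboxylate, via Yamaguchi mixed anhydride of the acid 43 (not isolated)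
Conditions: 2,4,6-Cl3C6H2COCl, Et3N, toluene, rt; then 42, DMAP, rt
Reagents that add atoms: none
Why: Yamaguchi esterification, where the aryl mixed anhydride and DMAP acylate the hindered C14′ hydroxyl at room temperature with retention at C14′.

Step 30
Reactants: 44 the linear ester from step 29
Product: 45 2-[(1E,3E)-4-{(2S,3R)-3-[(1Z,4S,6S,7E)-4-({2-[(2R,3Z,5Z,7Z,10R,12S,13E)-10-hydroxy-2-methoxy-11,11-dimethyl-12-(triethylsilyloxy)pentadeca-3,5,7,13-tetraen-1-yl]-1,3-oxazole-4-carbonyl}oxy)-5,5-dimethyl-6-(triethylsilyloxy)nona-1,7-dien-1-yl]oxiran-2-yl}buta-1,3-dien-1-yl]-1,3-oxazole-4-carboxylic acid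
Conditions: LiOH·H2O, THF/H2O (4:1), 0 °C; cold dilute HCl to pH 5
Reagents that add atoms: lithium hydroxide, [Li+].[OH-]
Why: Chemoselective saponification, in which the unhindered methyl ester and the trimethylsilyl ether are cleaved while the internal ester of the neopentyl secondary alcohol and the triethylsilyl ethers remain.

Step 31
Reactants: 45 the seco acid from step 30
Product: 47 16,16′-bis-O-triethylsilyl ether of the target macrodiolide, via Yamaguchi mixed anhydride of the seco acid 46 (not isolated)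
Conditions: 2,4,6-Cl3C6H2COCl, Et3N, THF, rt; then slow addition to DMAP, toluene (0.5 mM), rt
Reagents that add atoms: none
Why: Yamaguchi macrolactonisation at high dilution closes the 30-membered ring on the only free hydroxyl (C14) with retention, at a temperature the Z,Z,Z-triene and vinyl epoxide tolerate.

Step 32
Reactants: 47 16,16′-bis-O-triethylsilyl ether of the target macrodiolide
Product: 48 CNP0284709.4
Conditions: HF·pyridine, pyridine, THF, 0 °C→rt
Reagents that add atoms: none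
Why: Fluoride desilylation buffered with pyridine removes both allylic triethylsilyl ethers without opening the divinyl epoxide or isomerising the polyenes.

**Compound list**

1 | (E)-but-2-enal | C/C=C/C=O | starting material
2 | 1-methoxy-2-methyl-1-(trimethylsilyloxy)prop-1-ene | COC(O[Si](C)(C)C)=C(C)C | starting material
3 | methyl (3S,4E)-3-hydroxy-2,2-dimethylhex-4-enoate | C/C=C/[C@H](O)C(C)(C)C(=O)OC | intermediate
4 | methyl (3S,4E)-2,2-dimethyl-3-(triethylsilyloxy)hex-4-enoate | C/C=C/[C@H](O[Si](CC)(CC)CC)C(C)(C)C(=O)OC | intermediate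
5 | (3S,4E)-2,2-dimethyl-3-(triethylsilyloxy)hex-4-en-1-ol | C/C=C/[C@H](O[Si](CC)(CC)CC)C(C)(C)CO | intermediate
6 | (3S,4E)-2,2-dimethyl-3-(triethylsilyloxy)hex-4-enal | C/C=C/[C@H](O[Si](CC)(CC)CC)C(C)(C)C=O | intermediate
7 | 4,4,5,5-tetramethyl-2-(propa-1,2-dien-1-yl)-1,3,2-dioxaborolane | C=C=CB1OC(C)(C)C(C)(C)O1 | starting material
8 | O-pinacolboryl ether of 9 | C#CC[C@@H](OB1OC(C)(C)C(C)(C)O1)C(C)(C)[C@@H](O[Si](CC)(CC)CC)/C=C/C | intermediate
9 | (4R,6S,7E)-5,5-dimethyl-6-(triethylsilyloxy)non-7-en-1-yn-4-ol | C#CC[C@@H](O)C(C)(C)[C@@H](O[Si](CC)(CC)CC)/C=C/C | intermediate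
10 | O-pinacolboryl ether of 11 | C#CC[C@H](OB1OC(C)(C)C(C)(C)O1)C(C)(C)[C@@H](O[Si](CC)(CC)CC)/C=C/C | intermediate
11 | (4S,6S,7E)-5,5-dimethyl-6-(triethylsilyloxy)non-7-en-1-yn-4-ol | C#CC[C@H](O)C(C)(C)[C@@H](O[Si](CC)(CC)CC)/C=C/C | intermediate
12 | ethyl 3-(trimethylsilyl)prop-2-ynoate | CCOC(=O)C#C[Si](C)(C)C | starting material
13 | tert-butyl acetate | CC(=O)OC(C)(C)C | starting material
14 | lithium enolate of tert-butyl acetate | C=C(O[Li])OC(C)(C)C | intermediate
15 | tert-butyl 3-oxo-5-(trimethylsilyl)pent-4-ynoate | CC(C)(C)OC(=O)CC(=O)C#C[Si](C)(C)C | intermediate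
16 | tert-butyl (3R)-3-hydroxy-5-(trimethylsilyl)pent-4-ynoate | CC(C)(C)OC(=O)C[C@@H](O)C#C[Si](C)(C)C | intermediate
17 | tert-butyl (3R)-3-methoxy-5-(trimethylsilyl)pent-4-ynoate | CC(C)(C)OC(=O)C[C@@H](OC)C#C[Si](C)(C)C | intermediate
18 | (3R)-3-methoxy-5-(trimethylsilyl)pent-4-ynoic acid | OC(=O)C[C@@H](OC)C#C[Si](C)(C)C | intermediate
19 | methyl L-serinate hydrochloride | COC(=O)[C@H](CO)[NH3+].[Cl-] | starting material
20 | methyl N-[(3R)-3-methoxy-5-(trimethylsilyl)pent-4-ynoyl]-L-serinate | COC(=O)[C@H](CO)NC(=O)C[C@@H](OC)C#C[Si](C)(C)C | intermediate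
21 | methyl (4S)-2-[(2R)-2-methoxy-4-(trimethylsilyl)but-3-yn-1-yl]-4,5-dihydro-1,3-oxazole-4-carboxylate | COC(=O)[C@@H]1COC(C[C@@H](OC)C#C[Si](C)(C)C)=N1 | intermediate
22 | methyl 2-[(2R)-2-methoxy-4-(trimethylsilyl)but-3-yn-1-yl]-1,3-oxazole-4-carboxylate | COC(=O)c1coc(C[C@@H](OC)C#C[Si](C)(C)C)n1 | intermediate
23 | methyl 2-[(2R)-2-methoxybut-3-yn-1-yl]-1,3-oxazole-4-carboxylate | COC(=O)c1coc(C[C@@H](OC)C#C)n1 | intermediate
24 | (Z)-1,2-dichloroethene | Cl/C=C\Cl | starting material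
25 | (1Z,6R,8S,9E)-1-chloro-7,7-dimethyl-8-(triethylsilyloxy)undeca-1,9-dien-3-yn-6-ol | Cl/C=C\C#CC[C@@H](O)C(C)(C)[C@@H](O[Si](CC)(CC)CC)/C=C/C | intermediate
26 | methyl 2-[(2R,5Z,10R,12S,13E)-10-hydroxy-2-methoxy-11,11-dimethyl-12-(triethylsilyloxy)pentadeca-5,13-diene-3,7-diyn-1-yl]-1,3-oxazole-4-carboxylate | COC(=O)c1coc(C[C@@H](OC)C#C/C=C\C#CC[C@@H](O)C(C)(C)[C@@H](O[Si](CC)(CC)CC)/C=C/C)n1 | intermediate
27 | methyl 2-[(2R,3Z,5Z,7Z,10R,12S,13E)-10-hydroxy-2-methoxy-11,11-dimethyl-12-(triethylsilyloxy)pentadeca-3,5,7,13-tetraen-1-yl]-1,3-oxazole-4-carboxylate | COC(=O)c1coc(C[C@@H](OC)/C=C\C=C/C=C\C[C@@H](O)C(C)(C)[C@@H](O[Si](CC)(CC)CC)/C=C/C)n1 | intermediate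
28 | 2-[(2R,3Z,5Z,7Z,10R,12S,13E)-10-hydroxy-2-methoxy-11,11-dimethyl-12-(triethylsilyloxy)pentadeca-3,5,7,13-tetraen-1-yl]-1,3-oxazole-4-carboxylic acid | OC(=O)c1coc(C[C@@H](OC)/C=C\C=C/C=C\C[C@@H](O)C(C)(C)[C@@H](O[Si](CC)(CC)CC)/C=C/C)n1 | intermediate
29 | trimethylsilyl ester of 30 | C[Si](C)(C)OC(=O)c1coc(C[C@@H](OC)/C=C\C=C/C=C\C[C@@H](O[Si](C)(C)C)C(C)(C)[C@@H](O[Si](CC)(CC)CC)/C=C/C)n1 | intermediate
30 | 2-[(2R,3Z,5Z,7Z,10R,12S,13E)-2-methoxy-11,11-dimethyl-12-(triethylsilyloxy)-10-(trimethylsilyloxy)pentadeca-3,5,7,13-tetraen-1-yl]-1,3-oxazole-4-carboxylic acid | OC(=O)c1coc(C[C@@H](OC)/C=C\C=C/C=C\C[C@@H](O[Si](C)(C)C)C(C)(C)[C@@H](O[Si](CC)(CC)CC)/C=C/C)n1 | intermediate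
31 | methyl prop-2-ynoate | COC(=O)C#C | starting material
32 | methyl (2Z)-3-iodoprop-2-enoate | COC(=O)/C=C\I | intermediate
33 | (2Z)-3-iodoprop-2-en-1-ol | OC/C=C\I | intermediate
34 | (2Z,7S,9S,10E)-8,8-dimethyl-9-(triethylsilyloxy)dodeca-2,10-dien-4-yne-1,7-diol | OC/C=C\C#CC[C@H](O)C(C)(C)[C@@H](O[Si](CC)(CC)CC)/C=C/C | intermediate
35 | (4S,6S,7E)-1-[(2R,3S)-3-(hydroxymethyl)oxiran-2-yl]-5,5-dimethyl-6-(triethylsilyloxy)non-7-en-1-yn-4-ol | OC[C@@H]1O[C@@H]1C#CC[C@H](O)C(C)(C)[C@@H](O[Si](CC)(CC)CC)/C=C/C | intermediate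
36 | (1Z,4S,6S,7E)-1-[(2R,3S)-3-(hydroxymethyl)oxiran-2-yl]-5,5-dimethyl-6-(triethylsilyloxy)nona-1,7-dien-4-ol | OC[C@@H]1O[C@@H]1/C=C\C[C@H](O)C(C)(C)[C@@H](O[Si](CC)(CC)CC)/C=C/C | intermediate
37 | (2R,3R)-3-[(1Z,4S,6S,7E)-4-hydroxy-5,5-dimethyl-6-(triethylsilyloxy)nona-1,7-dien-1-yl]oxirane-2-carbaldehyde | O=C[C@@H]1O[C@@H]1/C=C\C[C@H](O)C(C)(C)[C@@H](O[Si](CC)(CC)CC)/C=C/C | intermediate
38 | (triphenylphosphoranylidene)acetaldehyde | O=CC=P(c1ccccc1)(c1ccccc1)c1ccccc1 | starting material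
39 | (2E)-3-{(2S,3R)-3-[(1Z,4S,6S,7E)-4-hydroxy-5,5-dimethyl-6-(triethylsilyloxy)nona-1,7-dien-1-yl]oxiran-2-yl}prop-2-enal | O=C/C=C/[C@@H]1O[C@@H]1/C=C\C[C@H](O)C(C)(C)[C@@H](O[Si](CC)(CC)CC)/C=C/C | intermediate
40 | methyl 2-(chloromethyl)-1,3-oxazole-4-carboxylate | COC(=O)c1coc(CCl)n1 | starting material
41 | methyl 2-[(diethoxyphosphoryl)methyl]-1,3-oxazole-4-carboxylate | COC(=O)c1coc(CP(=O)(OCC)OCC)n1 | intermediate
42 | methyl 2-[(1E,3E)-4-{(2S,3R)-3-[(1Z,4S,6S,7E)-4-hydroxy-5,5-dimethyl-6-(triethylsilyloxy)nona-1,7-dien-1-yl]oxiran-2-yl}buta-1,3-dien-1-yl]-1,3-oxazole-4-carboxylate | COC(=O)c1coc(/C=C/C=C/[C@@H]2O[C@@H]2/C=C\C[C@H](O)C(C)(C)[C@@H](O[Si](CC)(CC)CC)/C=C/C)n1 | intermediate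
43 | mixed anhydride of acid 30 with 2,4,6-trichlorobenzoic acid | O=C(OC(=O)c1coc(C[C@@H](OC)/C=C\C=C/C=C\C[C@@H](O[Si](C)(C)C)C(C)(C)[C@@H](O[Si](CC)(CC)CC)/C=C/C)n1)c1c(Cl)cc(Cl)cc1Cl | intermediate
44 | linear ester: 42 acylated at O-14′ by acid 30 (full name in step 29) | COC(=O)c1coc(/C=C/C=C/[C@@H]2O[C@@H]2/C=C\C[C@H](OC(=O)c2coc(C[C@@H](OC)/C=C\C=C/C=C\C[C@@H](O[Si](C)(C)C)C(C)(C)[C@@H](O[Si](CC)(CC)CC)/C=C/C)n2)C(C)(C)[C@@H](O[Si](CC)(CC)CC)/C=C/C)n1 | intermediate
45 | seco acid: free C1′ acid and free C14–OH, both C16 hydroxyls as triethylsilyl ethers (full name in step 30) | OC(=O)c1coc(/C=C/C=C/[C@@H]2O[C@@H]2/C=C\C[C@H](OC(=O)c2coc(C[C@@H](OC)/C=C\C=C/C=C\C[C@@H](O)C(C)(C)[C@@H](O[Si](CC)(CC)CC)/C=C/C)n2)C(C)(C)[C@@H](O[Si](CC)(CC)CC)/C=C/C)n1 | intermediate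
46 | mixed anhydride of seco acid 45 with 2,4,6-trichlorobenzoic acid | O=C(OC(=O)c1coc(/C=C/C=C/[C@@H]2O[C@@H]2/C=C\C[C@H](OC(=O)c2coc(C[C@@H](OC)/C=C\C=C/C=C\C[C@@H](O)C(C)(C)[C@@H](O[Si](CC)(CC)CC)/C=C/C)n2)C(C)(C)[C@@H](O[Si](CC)(CC)CC)/C=C/C)n1)c1c(Cl)cc(Cl)cc1Cl | intermediate
47 | 16,16′-bis-O-triethylsilyl ether of the target macrodiolide | C/C=C/[C@H](O[Si](CC)(CC)CC)C(C)(C)[C@@H]1C/C=C\[C@H]2O[C@H]2/C=C/C=C/c2nc(co2)C(=O)O[C@@H](C(C)(C)[C@@H](O[Si](CC)(CC)CC)/C=C/C)C\C=C/C=C\C=C/[C@H](OC)Cc2nc(co2)C(=O)O1 | intermediate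
48 | CNP0284709.4 (30-membered bis-oxazole macrodiolide with 9′,10′-cis-epoxide and 6-methoxy Z,Z,Z-triene) | C/C=C/[C@H](O)C(C)(C)[C@@H]1C/C=C\[C@H]2O[C@H]2/C=C/C=C/c2nc(co2)C(=O)O[C@@H](C(C)(C)[C@@H](O)/C=C/C)C\C=C/C=C\C=C/[C@H](OC)Cc2nc(co2)C(=O)O1 | target

**Totals and weak points**

Total step count: 32. Longest linear sequence: 16 steps (12 → 23 → 26 → 30 → 44 → 48: steps 7–14, 16–19, 29–32).

Step 5 (and, by the same token, step 6): the phosphoric-acid-catalysed allenylboration may be slow or poorly selective on this α-quaternary aldehyde with a β-silyloxy stereocentre. The fallback drops catalyst control and sets out from 6. A zinc Barbier propargylation (propargyl bromide, Zn dust, THF/saturated aqueous NH4Cl, 0 °C) gives both C14 epimers in one reaction. Because the route needs both, they are separated by chromatography and assigned by Mosher ester analysis. The 1,3-syn epimer is 9 and the 1,3-anti epimer is 11, so the fallback comes back at 9 and also supplies 11 for step 22. It makes no new compound (none, F0).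

Step 23: Sharpless epoxidation of a Z-allylic alcohol whose alkene is conjugated to an alkyne can be slow and only moderately selective, and the alkynyl epoxide is acid-sensitive. The fallback changes the order of events and sets out from 34. Zn(Cu/Ag) reduction of the enyne first gives (2Z,4Z,7S,9S,10E)-8,8-dimethyl-9-(triethylsilyloxy)dodeca-2,4,10-triene-1,7-diol F1. Sharpless epoxidation of this more electron-rich dienol (Ti(OiPr)4, L-(+)-diethyl tartrate, t-BuOOH, −25 °C) then acts only on the allylic-alcohol alkene and comes back at 36, so step 24 is no longer needed.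

Step 30: hydroxide may not distinguish cleanly between the terminal methyl ester and the internal ester. The fallback replaces the methyl ester by one removed reductively and sets out from 42. LiOH hydrolysis, with no second ester yet present, gives 2-[(1E,3E)-4-{(2S,3R)-3-[(1Z,4S,6S,7E)-4-hydroxy-5,5-dimethyl-6-(triethylsilyloxy)nona-1,7-dien-1-yl]oxiran-2-yl}buta-1,3-dien-1-yl]-1,3-oxazole-4-carboxylic acid F2. Esterification with excess 2,2,2-trichloroethanol (EDC·HCl, DMAP, CH2Cl2, 0 °C) gives its 2,2,2-trichloroethyl ester F3. Yamaguchi coupling with 30 through 43, as in step 29, gives the 2,2,2-trichloroethyl analogue of linear ester 44, F4. Zn dust in THF/aqueous NH4OAc at room temperature then removes the trichloroethyl group without any hydroxide, the trimethylsilyl ether is lost in the mildly acidic aqueous work-up, and the route comes back at 45.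

**Further compounds**

F0 | step 5 | none | none
F1 | step 23 | (2Z,4Z,7S,9S,10E)-8,8-dimethyl-9-(triethylsilyloxy)dodeca-2,4,10-triene-1,7-diol | OC/C=C\C=C/C[C@H](O)C(C)(C)[C@@H](O[Si](CC)(CC)CC)/C=C/C
F2 | step 30 | 2-[(1E,3E)-4-{(2S,3R)-3-[(1Z,4S,6S,7E)-4-hydroxy-5,5-dimethyl-6-(triethylsilyloxy)nona-1,7-dien-1-yl]oxiran-2-yl}buta-1,3-dien-1-yl]-1,3-oxazole-4-carboxylic acid | OC(=O)c1coc(/C=C/C=C/[C@@H]2O[C@@H]2/C=C\C[C@H](O)C(C)(C)[C@@H](O[Si](CC)(CC)CC)/C=C/C)n1
F3 | step 30 | 2,2,2-trichloroethyl ester of F2 | ClC(Cl)(Cl)COC(=O)c1coc(/C=C/C=C/[C@@H]2O[C@@H]2/C=C\C[C@H](O)C(C)(C)[C@@H](O[Si](CC)(CC)CC)/C=C/C)n1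
F4 | step 30 | 2,2,2-trichloroethyl analogue of linear ester 44 | ClC(Cl)(Cl)COC(=O)c1coc(/C=C/C=C/[C@@H]2O[C@@H]2/C=C\C[C@H](OC(=O)c2coc(C[C@@H](OC)/C=C\C=C/C=C\C[C@@H](O[Si](C)(C)C)C(C)(C)[C@@H](O[Si](CC)(CC)CC)/C=C/C)n2)C(C)(C)[C@@H](O[Si](CC)(CC)CC)/C=C/C)n1
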